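**Retrosynthetic overview**
- Target ⇒ (2E,4E,6E)-octa-2,4,6-trienoic acid (fragment C) + the 6-hydroxy decalin core (ester bond at O6), with the C11 acid masked as tert-butyl ester and 9-OH as a silyl ether.
- Core ⇒ a C8 ketone: C12 aldehyde by enol triflate carbonylation, O6 by peracid oxidation of the dienol ether, O9 by Rubottom oxidation, C10 methyl by cuprate addition (this sets the cis ring fusion).
- Ring B ⇒ intramolecular Knoevenagel-type aldol condensation of C9 onto the C10 ketone; the open chain comes from Michael union of fragment A (hydroxymethylene ketone from 3-methylcyclohex-2-enone) with fragment B (vinyl β-keto ester from tert-butyl acetate and acrolein).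
- Ring order: ring A is carried in from 3-methylcyclohex-2-enone; ring B is the only ring formed. The core is made racemic and the absolute configuration is fixed by kinetic resolution of the 6-alcohol before esterification.

Assumption: the target is taken exactly as drawn, (5R,6R,9R,10S) in drimane numbering (used in the Why lines; C9, C8, C7, C6, C5, C10 = C1, C2, C3, C4, C4a, C8a of the naphthalene names), i.e. a cis-fused decalin with 10-Me, 5-H, O6 and 9-OH on one face; compounds 11–21 are racemic and are drawn as the enantiomer that leads to the target.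

**Step 1**
Reactants: 1 3-methylcyclohex-2-en-1-one
Product: 3 trimethyl[(3,3-dimethylcyclohex-1-en-1-yl)oxy]silane, via lithium enolate 2 (not isolated)
Conditions: Me2CuLi, Et2O, 0 °C; then Me3SiCl, Et3N, 0 °C to rt
Reagents that add atoms: lithium dimethylcuprate, [Li+].C[Cu-]C; chlorotrimethylsilane, C[Si](C)(C)Cl
Why: Cuprate 1,4-addition builds the gem-dimethyl carbon (C4) and gives the enolate regiospecifically on the hindered side (C5), which is trapped as the silyl enol ether; no stereocentre is formed.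

**Step 2**
Reactants: 3 trimethyl[(3,3-dimethylcyclohex-1-en-1-yl)oxy]silane
Product: 5 (2Z)-2-(hydroxymethylidene)-3,3-dimethylcyclohexan-1-one, via potassium enolate 4 (not isolated)
Conditions: KOt-Bu, THF, −15 °C; then HCO2CH2CF3, −78 to 0 °C; 1 M HCl
Reagents that add atoms: 2,2,2-trifluoroethyl formate, O=COCC(F)(F)F
Why: tert-Butoxide attacks silicon and releases the copper-free potassium enolate with its double bond still towards C5 (no proton source, so no equilibration), and Claisen-type C-formylation then gives the chelated hydroxymethylene ketone that activates C5 for the Michael step.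

**Step 3**
Reactants: 6 tert-butyl acetate; 7 acrolein
Product: 9 tert-butyl 3-hydroxypent-4-enoate (racemic), via lithium enolate 8 (not isolated)
Conditions: LiN(i-Pr)2, THF, −78 °C; then 7, −78 °C; AcOH
Reagents that add atoms: none
Why: Aldol addition of the ester enolate to the aldehyde carbonyl of acrolein (1,2-addition at low temperature); the carbinol centre is removed in step 4.

**Step 4**
Reactants: 9 tert-butyl 3-hydroxypent-4-enoate
Product: 10 tert-butyl 3-oxopent-4-enoate
Conditions: Dess–Martin periodinane, CH2Cl2, 0 °C to rt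
Reagents that add atoms: none
Why: Dess–Martin oxidation of the allylic alcohol gives the vinyl β-keto ester (a Nazarov-type annulation reagent), which is used at once because it polymerises.

**Step 5**
Reactants: 5 (2Z)-2-(hydroxymethylidene)-3,3-dimethylcyclohexan-1-one; 10 tert-butyl 3-oxopent-4-enoate
Product: 12 tert-butyl 5-[(1R)-2,2-dimethyl-6-oxocyclohexyl]-3-oxopentanoate (racemic), via Michael adduct 11 (not isolated)
Conditions: Et3N (10 mol %), CH2Cl2, 0 °C to rt; then K2CO3 (20 mol %), MeOH, rt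
Reagents that add atoms: none
Why: Amine-catalysed Michael addition of the acidic hydroxymethylene ketone to the vinyl ketone joins fragments A and B at C5–C6, and retro-Claisen deformylation (methanolysis) of the non-enolisable β-keto aldehyde then leaves C5–H as a racemic stereocentre.

**Step 6**
Reactants: 12 tert-butyl 5-[(1R)-2,2-dimethyl-6-oxocyclohexyl]-3-oxopentanoate
Product: 13 tert-butyl (4aR)-5,5-dimethyl-2-oxo-2,3,4,4a,5,6,7,8-octahydronaphthalene-1-carboxylate (racemic)
Conditions: piperidine (20 mol %), AcOH (20 mol %), benzene, reflux, Dean–Stark trap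
Reagents that add atoms: none
Why: Intramolecular Knoevenagel-type aldol condensation: the doubly activated C9 methylene adds to the C10 ring ketone and loses water, closing ring B as the conjugated alkylidene β-keto ester; C5 is the only stereocentre.

**Step 7**
Reactants: 13 tert-butyl (4aR)-5,5-dimethyl-2-oxo-2,3,4,4a,5,6,7,8-octahydronaphthalene-1-carboxylate
Product: 15 tert-butyl (4aR,8aS)-5,5,8a-trimethyl-2-[(triethylsilyl)oxy]-3,4,4a,5,6,7,8,8a-octahydronaphthalene-1-carboxylate (racemic), via lithium enolate 14 (not isolated)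
Conditions: Me2CuLi, Et2O/THF, −78 to −30 °C; then Et3SiCl, Et3N, −30 °C to rt
Reagents that add atoms: lithium dimethylcuprate, [Li+].C[Cu-]C; chlorotriethylsilane, CC[Si](Cl)(CC)CC
Why: Cuprate 1,4-addition to the doubly activated alkene delivers methyl to C10 on the face of H-5 (the other face is blocked by the axial C4 methyl), giving the cis ring fusion as in Me2CuLi additions to octalones; the β-keto ester enolate is then O-silylated.

**Step 8**
Reactants: 15 tert-butyl (4aR,8aS)-5,5,8a-trimethyl-2-[(triethylsilyl)oxy]-3,4,4a,5,6,7,8,8a-octahydronaphthalene-1-carboxylate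
Product: 16 tert-butyl (1R,4aR,8aS)-5,5,8a-trimethyl-2-oxo-1-[(triethylsilyl)oxy]decahydronaphthalene-1-carboxylate (racemic)
Conditions: dimethyldioxirane, acetone/CH2Cl2, −40 to 0 °C
Reagents that add atoms: dimethyldioxirane, CC1(C)OO1
Why: Rubottom oxidation: the silyl enol ether is epoxidised from the convex face of the cis-decalin (the face of the C10 methyl and H-5) and 1,4-silyl migration gives the α-silyloxy ketone, setting C9 with oxygen on that face.

**Step 9**
Reactants: 16 tert-butyl (1R,4aR,8aS)-5,5,8a-trimethyl-2-oxo-1-[(triethylsilyl)oxy]decahydronaphthalene-1-carboxylate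
Product: 18 tert-butyl (1R,4aR,8aS)-5,5,8a-trimethyl-1-[(triethylsilyl)oxy]-2-{[(trifluoromethyl)sulfonyl]oxy}-1,4,4a,5,6,7,8,8a-octahydronaphthalene-1-carboxylate (racemic), via potassium enolate 17 (not isolated)
Conditions: KN(SiMe3)2, THF, −78 °C; then Comins' reagent, −78 to 0 °C
Reagents that add atoms: N-(5-chloropyridin-2-yl)-1,1,1-trifluoro-N-[(trifluoromethyl)sulfonyl]methanesulfonamide (Comins' reagent), O=S(=O)(N(c1ccc(Cl)cn1)S(=O)(=O)C(F)(F)F)C(F)(F)F
Why: The ketone can enolise only towards C7 because C9 is quaternary, and O-triflation of the enolate gives the C7=C8 enol triflate without touching a stereocentre.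

**Step 10**
Reactants: 18 the enol triflate
Product: 19 tert-butyl (1R,4aR,8aS)-2-formyl-5,5,8a-trimethyl-1-[(triethylsilyl)oxy]-1,4,4a,5,6,7,8,8a-octahydronaphthalene-1-carboxylate (racemic)
Conditions: Pd(PPh3)4 (5 mol %), CO (1 atm), Bu3SnH (slow addition), THF, 50 °C
Reagents that add atoms: carbon monoxide, [C-]#[O+]
Why: Stille reductive carbonylation (formylation) of the vinyl triflate: oxidative addition of zerovalent palladium, CO insertion and hydride transfer from tin install C12 as the enal; no stereocentre is involved.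

**Step 11**
Reactants: 19 the enal
Product: 21 tert-butyl (1R,4R,4aR,8aS)-2-formyl-4-hydroxy-5,5,8a-trimethyl-1-[(triethylsilyl)oxy]-1,4,4a,5,6,7,8,8a-octahydronaphthalene-1-carboxylate (racemic), via silyl dienol ether 20 (not isolated)
Conditions: Me3SiCl, KN(SiMe3)2 (in situ trapping), THF, −78 °C; then mCPBA, CH2Cl2, −20 °C; aq. citric acid
Reagents that add atoms: 3-chloroperoxybenzoic acid, OOC(=O)c1cccc(Cl)c1
Why: Vinylogous Rubottom oxidation: γ-deprotonation and O-silylation give the dienol ether, whose terminal C6=C7 bond is attacked by the peracid from the convex face (as in the 6β-hydroxylation of steroid dienol ethers), so O6 ends up cis to H-5.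

**Step 12**
Reactants: 21 the racemic 6-alcohol
Product: 22 tert-butyl (1R,4R,4aR,8aS)-2-formyl-4-hydroxy-5,5,8a-trimethyl-1-[(triethylsilyl)oxy]-1,4,4a,5,6,7,8,8a-octahydronaphthalene-1-carboxylate (single enantiomer)
Conditions: (R)-2-phenyl-2,3-dihydroimidazo[2,1-b][1,3]benzothiazole (5 mol %), (i-PrCO)2O (0.6 equiv), i-Pr2NEt, CHCl3, 0 °C, to about 58 % conversion; chromatography
Reagents that add atoms: none
Why: Acylative kinetic resolution with Birman's isothiourea catalyst: by the usual alkenyl π-recognition model the (4S) enantiomer is acylated faster, so running past half conversion leaves the required alcohol enantiopure (at most 50 % yield) and fixes the absolute configuration of all four stereocentres.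

**Step 13**
Reactants: 23 ethyl (2E,4E)-hexa-2,4-dienoate (ethyl sorbate)
Product: 24 (2E,4E)-hexa-2,4-dien-1-ol
Conditions: i-Bu2AlH, CH2Cl2, −78 °C; then H2O
Reagents that add atoms: none
Why: 1,2-Reduction of the dienoate by the aluminium hydride gives the dienol without touching the alkenes.

**Step 14**
Reactants: 24 (2E,4E)-hexa-2,4-dien-1-ol
Product: 25 (2E,4E)-hexa-2,4-dienal
Conditions: MnO2, CH2Cl2, rt
Reagents that add atoms: none
Why: Allylic oxidation with MnO2 gives the dienal without E/Z isomerisation; it is made fresh because it autoxidises.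

**Step 15**
Reactants: 25 (2E,4E)-hexa-2,4-dienal
Product: 26 ethyl (2E,4E,6E)-octa-2,4,6-trienoate
Conditions: Ph3P=CHCO2Et, CH2Cl2, rt
Reagents that add atoms: ethyl (triphenylphosphoranylidene)acetate, CCOC(=O)C=P(c1ccccc1)(c1ccccc1)c1ccccc1
Why: Wittig olefination with the stabilised ylide forms the new alkene with E selectivity.

**Step 16**
Reactants: 26 ethyl (2E,4E,6E)-octa-2,4,6-trienoate
Product: 27 (2E,4E,6E)-octa-2,4,6-trienoic acid
Conditions: LiOH, THF/H2O, rt; then 1 M HCl
Reagents that add atoms: lithium hydroxide, [Li+].[OH-]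
Why: Saponification of the ethyl ester under mild conditions keeps the triene geometry.

**Step 17**
Reactants: 22 the resolved 6-alcohol; 27 (2E,4E,6E)-octa-2,4,6-trienoic acid
Product: 29 tert-butyl (1R,4R,4aR,8aS)-2-formyl-5,5,8a-trimethyl-4-{[(2E,4E,6E)-octa-2,4,6-trienoyl]oxy}-1-[(triethylsilyl)oxy]-1,4,4a,5,6,7,8,8a-octahydronaphthalene-1-carboxylate, via mixed anhydride 28 (not isolated)
Conditions: 27, 2,4,6-Cl3C6H2COCl, Et3N, THF, rt; then 22, 4-(dimethylamino)pyridine, toluene, rt to 40 °C
Reagents that add atoms: none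
Why: Yamaguchi esterification: the pyridine catalyst transfers the trienoyl group of the mixed anhydride to the hindered 6-OH with retention at C6, while the tertiary silyl ether and the aldehyde stay inert.

**Step 18**
Reactants: 29 the protected ester
Product: 30 (1R,4R,4aR,8aS)-2-formyl-1-hydroxy-5,5,8a-trimethyl-4-{[(2E,4E,6E)-octa-2,4,6-trienoyl]oxy}-1,4,4a,5,6,7,8,8a-octahydronaphthalene-1-carboxylic acid (CNP0234478.8)
Conditions: CF3CO2H/CH2Cl2/H2O (20:75:5), 0 °C to rt
Reagents that add atoms: none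
Why: Acidolysis removes the tert-butyl ester (E1 loss of isobutene) and the tertiary silyl ether in one operation; the allylic ester and the C9 carbinol do not ionise because the alkene is electron-poor.

**Compound list**
1 | 3-methylcyclohex-2-en-1-one | CC1=CC(=O)CCC1 | starting material
2 | lithium 3,3-dimethylcyclohex-1-en-1-olate | [Li+].[O-]C1=CC(C)(C)CCC1 | intermediate
3 | trimethyl[(3,3-dimethylcyclohex-1-en-1-yl)oxy]silane | C[Si](C)(C)OC1=CC(C)(C)CCC1 | intermediate
4 | potassium 3,3-dimethylcyclohex-1-en-1-olate | [K+].[O-]C1=CC(C)(C)CCC1 | intermediate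
5 | (2Z)-2-(hydroxymethylidene)-3,3-dimethylcyclohexan-1-one | O/C=C1\C(=O)CCCC1(C)C | intermediate
6 | tert-butyl acetate | CC(=O)OC(C)(C)C | starting material
7 | acrolein (prop-2-enal) | C=CC=O | starting material
8 | lithium 1-tert-butoxyethen-1-olate | [Li+].[O-]C(=C)OC(C)(C)C | intermediate
9 | tert-butyl 3-hydroxypent-4-enoate (racemic) | C=CC(O)CC(=O)OC(C)(C)C | intermediate
10 | tert-butyl 3-oxopent-4-enoate | C=CC(=O)CC(=O)OC(C)(C)C | intermediate
11 | tert-butyl 5-(1-formyl-2,2-dimethyl-6-oxocyclohexyl)-3-oxopentanoate (racemic) | O=CC1(CCC(=O)CC(=O)OC(C)(C)C)C(=O)CCCC1(C)C | intermediate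
12 | tert-butyl 5-[(1R)-2,2-dimethyl-6-oxocyclohexyl]-3-oxopentanoate (racemic) | CC1(C)CCCC(=O)[C@@H]1CCC(=O)CC(=O)OC(C)(C)C | intermediate
13 | tert-butyl (4aR)-5,5-dimethyl-2-oxo-2,3,4,4a,5,6,7,8-octahydronaphthalene-1-carboxylate (racemic) | C1CC(=O)C(C(=O)OC(C)(C)C)=C2CCCC(C)(C)[C@@H]12 | intermediate
14 | lithium (4aR,8aS)-1-(tert-butoxycarbonyl)-5,5,8a-trimethyl-3,4,4a,5,6,7,8,8a-octahydronaphthalen-2-olate (racemic) | [Li+].C1CC([O-])=C(C(=O)OC(C)(C)C)[C@@]2(C)CCCC(C)(C)[C@@H]12 | intermediate
15 | tert-butyl (4aR,8aS)-5,5,8a-trimethyl-2-[(triethylsilyl)oxy]-3,4,4a,5,6,7,8,8a-octahydronaphthalene-1-carboxylate (racemic) | C1CC(O[Si](CC)(CC)CC)=C(C(=O)OC(C)(C)C)[C@@]2(C)CCCC(C)(C)[C@@H]12 | intermediate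
16 | tert-butyl (1R,4aR,8aS)-5,5,8a-trimethyl-2-oxo-1-[(triethylsilyl)oxy]decahydronaphthalene-1-carboxylate (racemic) | C1CC(=O)[C@@](O[Si](CC)(CC)CC)(C(=O)OC(C)(C)C)[C@@]2(C)CCCC(C)(C)[C@@H]12 | intermediate
17 | potassium (1R,4aR,8aS)-1-(tert-butoxycarbonyl)-5,5,8a-trimethyl-1-[(triethylsilyl)oxy]-1,4,4a,5,6,7,8,8a-octahydronaphthalen-2-olate (racemic) | [K+].C1C=C([O-])[C@@](O[Si](CC)(CC)CC)(C(=O)OC(C)(C)C)[C@@]2(C)CCCC(C)(C)[C@@H]12 | intermediate
18 | tert-butyl (1R,4aR,8aS)-5,5,8a-trimethyl-1-[(triethylsilyl)oxy]-2-{[(trifluoromethyl)sulfonyl]oxy}-1,4,4a,5,6,7,8,8a-octahydronaphthalene-1-carboxylate (racemic) | C1C=C(OS(=O)(=O)C(F)(F)F)[C@@](O[Si](CC)(CC)CC)(C(=O)OC(C)(C)C)[C@@]2(C)CCCC(C)(C)[C@@H]12 | intermediate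
19 | tert-butyl (1R,4aR,8aS)-2-formyl-5,5,8a-trimethyl-1-[(triethylsilyl)oxy]-1,4,4a,5,6,7,8,8a-octahydronaphthalene-1-carboxylate (racemic) | C1C=C(C=O)[C@@](O[Si](CC)(CC)CC)(C(=O)OC(C)(C)C)[C@@]2(C)CCCC(C)(C)[C@@H]12 | intermediate
20 | tert-butyl (1R,4aR,8aS)-5,5,8a-trimethyl-1-[(triethylsilyl)oxy]-2-{[(trimethylsilyl)oxy]methylidene}-1,2,4a,5,6,7,8,8a-octahydronaphthalene-1-carboxylate (racemic, enol ether geometry not fixed) | C1=CC(=CO[Si](C)(C)C)[C@@](O[Si](CC)(CC)CC)(C(=O)OC(C)(C)C)[C@@]2(C)CCCC(C)(C)[C@@H]12 | intermediate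
21 | tert-butyl (1R,4R,4aR,8aS)-2-formyl-4-hydroxy-5,5,8a-trimethyl-1-[(triethylsilyl)oxy]-1,4,4a,5,6,7,8,8a-octahydronaphthalene-1-carboxylate (racemic) | O[C@@H]1C=C(C=O)[C@@](O[Si](CC)(CC)CC)(C(=O)OC(C)(C)C)[C@@]2(C)CCCC(C)(C)[C@@H]12 | intermediate
22 | tert-butyl (1R,4R,4aR,8aS)-2-formyl-4-hydroxy-5,5,8a-trimethyl-1-[(triethylsilyl)oxy]-1,4,4a,5,6,7,8,8a-octahydronaphthalene-1-carboxylate (single enantiomer) | O[C@@H]1C=C(C=O)[C@@](O[Si](CC)(CC)CC)(C(=O)OC(C)(C)C)[C@@]2(C)CCCC(C)(C)[C@@H]12 | intermediate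
23 | ethyl (2E,4E)-hexa-2,4-dienoate | C/C=C/C=C/C(=O)OCC | starting material
24 | (2E,4E)-hexa-2,4-dien-1-ol | C/C=C/C=C/CO | intermediate
25 | (2E,4E)-hexa-2,4-dienal | C/C=C/C=C/C=O | intermediate
26 | ethyl (2E,4E,6E)-octa-2,4,6-trienoate | C/C=C/C=C/C=C/C(=O)OCC | intermediate
27 | (2E,4E,6E)-octa-2,4,6-trienoic acid | C/C=C/C=C/C=C/C(=O)O | intermediate
28 | (2E,4E,6E)-octa-2,4,6-trienoic 2,4,6-trichlorobenzoic anhydride | C/C=C/C=C/C=C/C(=O)OC(=O)c1c(Cl)cc(Cl)cc1Cl | intermediate
29 | tert-butyl (1R,4R,4aR,8aS)-2-formyl-5,5,8a-trimethyl-4-{[(2E,4E,6E)-octa-2,4,6-trienoyl]oxy}-1-[(triethylsilyl)oxy]-1,4,4a,5,6,7,8,8a-octahydronaphthalene-1-carboxylate | C/C=C/C=C/C=C/C(=O)O[C@@H]1C=C(C=O)[C@@](O[Si](CC)(CC)CC)(C(=O)OC(C)(C)C)[C@@]2(C)CCCC(C)(C)[C@@H]12 | intermediate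
30 | (1R,4R,4aR,8aS)-2-formyl-1-hydroxy-5,5,8a-trimethyl-4-{[(2E,4E,6E)-octa-2,4,6-trienoyl]oxy}-1,4,4a,5,6,7,8,8a-octahydronaphthalene-1-carboxylic acid | C/C=C/C=C/C=C/C(=O)O[C@@H]1C=C(C=O)[C@@](O)(C(=O)O)[C@@]2(C)CCCC(C)(C)[C@@H]12 | target

**Total step count:** 18

**Longest linear sequence:** 12 steps (1, 2, 5–12, 17, 18; the branch through steps 3 and 4 is equally long)

**Steps most likely to fail**

Step 7 (methyl addition at the hindered, fully substituted C10 and the cis selectivity). If the cuprate is sluggish or gives the trans isomer, the methyl group is brought in as a cyclopropane. Setting out from 13, trimethylsulfoxonium iodide and NaH in DMSO (Corey–Chaykovsky cyclopropanation) give the cyclopropane-fused keto ester F1, with the new CH2 on the face of H-5. Li in NH3/THF at −78 °C then cleaves the exocyclic cyclopropane bond that overlaps with the ketone. This produces the C10 methyl and the lithium enolate 14, which is silylated with Et3SiCl to come back to the route at 15.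

Step 11 (peracid attack at C6 rather than at the enol ether carbon C8, and facial selectivity). If α-oxidation competes, the same silyl dienol ether 20, made from 19, is photo-oxygenated (O2, 5,10,15,20-tetraphenylporphyrin, visible light, CH2Cl2, −78 °C). The [4+2] adduct, the silyl peroxy acetal F2, can carry oxygen only at C6 and C12. Reduction of its O–O bond with thiourea and loss of the silyl hemiacetal come back to the route at 21.

Step 12 (selectivity factor of the kinetic resolution on a hindered cyclic alcohol). If the selectivity is too low, 21 is resolved through covalent diastereomers. Esterification with (S)-2-methoxy-2-phenylacetic acid (dicyclohexylcarbodiimide, 4-(dimethylamino)pyridine, CH2Cl2) gives the O-methylmandelate of the (4R) alcohol F3 and the O-methylmandelate of the (4S) alcohol F4, which are separated on silica. Methanolysis of F3 (K2CO3, MeOH, 0 °C) comes back to the route at 22.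

**Further compounds**
F1 | step 7 | tert-butyl 5,5-dimethyl-2-oxooctahydro-1,8a-methanonaphthalene-1(2H)-carboxylate, cyclopropane CH2 on the face of H-4a (racemic) | C1CC(=O)[C@]3(C(=O)OC(C)(C)C)C[C@@]32CCCC(C)(C)[C@@H]12
F2 | step 11 | [4+2] endoperoxide of 20: O–O bridge from C4 to the former enol ether carbon CH(OSiMe3), on the face of H-4a (racemic, acetal carbon not fixed) | C[Si](C)(C)OC3OO[C@@H]1C=C3[C@@](O[Si](CC)(CC)CC)(C(=O)OC(C)(C)C)[C@@]2(C)CCCC(C)(C)[C@@H]12
F3 | step 12 | (2S)-2-methoxy-2-phenylacetate of 22 | CO[C@@H](c1ccccc1)C(=O)O[C@@H]1C=C(C=O)[C@@](O[Si](CC)(CC)CC)(C(=O)OC(C)(C)C)[C@@]2(C)CCCC(C)(C)[C@@H]12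
F4 | step 12 | (2S)-2-methoxy-2-phenylacetate of the enantiomer of 22 | CO[C@@H](c1ccccc1)C(=O)O[C@H]1C=C(C=O)[C@](O[Si](CC)(CC)CC)(C(=O)OC(C)(C)C)[C@]2(C)CCCC(C)(C)[C@H]12
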